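Matched one to one, the partner leaves 20.0 % of the substrate over, but what I want is how much single product stands at the reading in each of the four vessels.

    partner + single product → double product + by-product (k1 = 0.257 L mol⁻¹ s⁻¹)
    partner + tris adduct → tetra adduct + by-product (k2 = 0.0101 L mol⁻¹ s⁻¹)
    partner + double product → tris adduct + by-product (k3 = 1.92 L mol⁻¹ s⁻¹)
    substrate + single product → side product (k4 = 0.386 L mol⁻¹ s⁻¹)
    substrate + partner → single product + by-product (k5 = 0.597 L mol⁻¹ s⁻¹)

| flask | substrate | partner | time | remark |
|---|---|---|---|---|
| violet | 0.10 M | 0.800 equiv (fed, over 12.0 s) | 15 s | all but partner at the start; partner goes in evenly over 12.0 s, the run ends at 15 s |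
| red | 0.10 M (fed, over 12.0 s) | 0.800 equiv | 15 s | all but substrate at the start; substrate goes in evenly over 12.0 s, the run ends at 15 s |
| blue | 0.10 M | 0.800 equiv |  | one stirred flow tank at steady state, fed with the mixture as stated, mean residence time 15 s |
| grey | 0.10 M | 0.800 equiv | 15 s | a closed flask charged with all of it at once and left for 15 s |

- percentages count the substrate that a species holds: one side product counts as two
- the stated concentrations are those of everything mixed, before any reaction; amounts are the same in each set-up
- the feed brings no volume worth counting
- run time (violet): 15 s

* the set-up with the highest amount of single product at the outlet or at the end, in percent of the substrate put in ("none" if the first two lie within 2 percentage points) (violet / red / blue / grey / none)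
* amount of single product at the outlet or at the end, in percent of the substrate put in, violet
* amount of single product at the outlet or at the end, in percent of the substrate put in, red
* amount of single product at the outlet or at the end, in percent of the substrate put in, blue
* amount of single product at the outlet or at the end, in percent of the substrate put in, grey

I reckon pseudo-first-order, with the constants taken at the whole charge of both reagents. Substrate becomes single product with constant a, which is its rate constant times the partner: 0.0478 s⁻¹. Single product is lost with constant b, from its steps with partner and with substrate: 0.0592 s⁻¹. So at time t the yield is y(t) = a/(b − a)·(e^(−at) − e^(−bt)).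

A fed charge starts late. The fed age τ, the mean time a steadily fed charge has stood in the flask at the reading, is the reading time minus half the feed time: 9.00 s.

Grey runs at full age and gives me 32.2 %. Violet and red run at τ and give 26.6 %. The steady balance of the blue tank, with the same constants, gives 22.1 %. I took the constants at the whole charge, so I trust the order more than the figures.

The forecast names grey, with violet 21.5 %, red 22 %, blue 17.8 % and grey 26.4 %, lower than my figures. Its ground is that “either feed loses time”.

The simulation gives grey as best, with violet 21.5 %, red 21.8 %, blue 17.7 % and grey 26.8 %. Grey holds 20.7 % of single product at 7.50 s, earlier than τ, and red holds 21.8 % at 15 s. The fed age gives a ratio of red to grey of 0.826, and the two flasks read 0.813. Red with 2.00 equiv of partner has the same τ of 9.00 s. The same formula gives it 42.0 %, and that flask holds 38.0 %.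

Its constants are made up, and the outcome is calculated.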